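The ten-membered carbocycle is closed last, across C6–C7 (C6 carries the acetate, C7 the isopropyl group), after both oxiranes are in place. The cis C6–O/C7–C11 pair beside the C4–C5 epoxide is read as a syn homoallylic alcohol: intramolecular allylboration of an α,β-epoxy aldehyde by a (Z)-allyl pinacolboronate forms the ring, the C6–C7 bond and both stereocentres through one chair transition state, leaving an isopropenyl group that is hydrogenated. The precursor is an open-chain bis-epoxide (C6 primary alcohol, C2 silyl ether, (Z)-2-methylallylboronate terminus), built from geranyl acetate by Z-selective iodo-olefination, a catalytic asymmetric vinylogous Mukaiyama aldol reaction and two hydroxyl-directed epoxidations.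

Key step: step 13

Remark: the ring is numbered as in germacrane (C1/C10 and C4/C5 are the oxirane carbons, C2 carries the angelate, C6 the acetate, C7 the isopropyl group with C11 as its methine); open-chain intermediates are numbered as chains.

Step 1
Reactants: 1 geranyl acetate, (2E)-3,7-dimethylocta-2,6-dien-1-yl acetate
Product: 2 (2E)-5-(3,3-dimethyloxiran-2-yl)-3-methylpent-2-en-1-yl acetate (racemic at the oxirane CH)
Conditions: mCPBA (1.0 equiv), NaHCO3, CH2Cl2, 0 °C
Reagents that add atoms: meta-chloroperbenzoic acid, O=C(OO)c1cccc(Cl)c1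
Why: Prilezhaev epoxidation should select the electron-rich 6,7-olefin because the 2,3-olefin is deactivated by the allylic acetoxy group; the racemic centre is destroyed in step 2.

Step 2
Reactants: 2 (2E)-5-(3,3-dimethyloxiran-2-yl)-3-methylpent-2-en-1-yl acetate
Product: 4 (2E)-3-methyl-6-oxohex-2-en-1-yl acetate, via 6,7-diol 3 (not isolated)
Conditions: H5IO6, THF–H2O, 0 °C → rt
Reagents that add atoms: none
Why: Acid-mediated hydrolysis of the epoxide to the vicinal diol followed by Malaprade glycol cleavage should excise acetone and leave the aldehyde without touching the allylic acetate.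

Step 3
Reactants: 4 (2E)-3-methyl-6-oxohex-2-en-1-yl acetate; 5 ethyltriphenylphosphonium iodide
Product: 9 (2E,6Z)-7-iodo-3-methylocta-2,6-dien-1-yl acetate, via ethylidenetriphenylphosphorane 6 (not isolated), via (1-iodoethyl)triphenylphosphonium iodide 7 (not isolated), via (1-iodoethylidene)triphenylphosphorane 8 (not isolated)
Conditions: 5, n-BuLi, THF, 0 °C; I2, −78 °C; NaHMDS, −20 °C; then 4, −78 °C → rt
Reagents that add atoms: iodine, II
Why: The Stork–Zhao-type Wittig olefination with the α-iodo ylide is kinetically Z-selective for aliphatic aldehydes and should place iodine cis to the chain, the geometry that is later transmitted to C7; any minor E isomer is removed by chromatography.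

Step 4
Reactants: 9 (2E,6Z)-7-iodo-3-methylocta-2,6-dien-1-yl acetate
Product: 10 (2E,6Z)-7-iodo-3-methylocta-2,6-dien-1-ol
Conditions: K2CO3, MeOH, 0 °C → rt
Reagents that add atoms: none
Why: Base-catalysed transesterification should remove the acetate while the vinyl iodide and both olefin geometries are untouched.

Step 5
Reactants: 10 (2E,6Z)-7-iodo-3-methylocta-2,6-dien-1-ol
Product: 11 (2E,6Z)-7-iodo-3-methylocta-2,6-dienal
Conditions: MnO2, CH2Cl2, rt
Reagents that add atoms: none
Why: Manganese dioxide oxidises allylic alcohols chemoselectively and should give the enal without E/Z isomerisation of the 2,3-olefin.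

Step 6
Reactants: 12 methyl 3-methylbut-2-enoate
Product: 13 tert-butyl[(1-methoxy-3-methylbuta-1,3-dien-1-yl)oxy]dimethylsilane (silyl dienol ether of methyl senecioate)
Conditions: LDA, THF–DMPU, −78 °C; TBSCl, −78 °C → rt
Reagents that add atoms: tert-butyldimethylsilyl chloride, CC(C)(C)[Si](C)(C)Cl
Why: Kinetic γ-deprotonation of the senecioate and O-silylation of the dienolate should give the vinylketene silyl acetal.

Step 7
Reactants: 11 (2E,6Z)-7-iodo-3-methylocta-2,6-dienal; 13 silyl dienol ether of methyl senecioate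
Product: 15 methyl (2E,5R,6E,10Z)-5-hydroxy-11-iodo-3,7-dimethyldodeca-2,6,10-trienoate, via trichlorosilyl ether 14 (not isolated)
Conditions: SiCl4 (1.1 equiv), (R,R)-Denmark BINAM-derived bis-phosphoramide (5 mol%), i-Pr2NEt (10 mol%), CH2Cl2, −78 °C; sat. aq. NaHCO3
Reagents that add atoms: none
Why: In this Lewis-base-activated vinylogous Mukaiyama aldol reaction the chiral phosphoramide-bound trichlorosilyl cation activates the conjugated aldehyde, the dienolate should attack through its γ-carbon to give the E-enoate, and the (R,R)-catalyst is expected to direct it to the Re face, which sets C5 as R (the future C2).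

Step 8
Reactants: 15 methyl (2E,5R,6E,10Z)-5-hydroxy-11-iodo-3,7-dimethyldodeca-2,6,10-trienoate
Product: 16 methyl (2E,5R)-5-hydroxy-5-{(2S,3S)-3-[(3Z)-4-iodopent-3-en-1-yl]-3-methyloxiran-2-yl}-3-methylpent-2-enoate
Conditions: Ti(Oi-Pr)4 (20 mol%), t-BuOOH (decane), 4 Å MS, CH2Cl2, −20 °C
Reagents that add atoms: tert-butyl hydroperoxide, CC(C)(C)OO
Why: In this hydroxyl-directed epoxidation A(1,3) strain with the methyl group cis to the carbinol holds C5–H in the olefin plane, so the titanium-bound peroxide should be delivered to the face that gives the threo (5R,6S,7S) epoxy alcohol; the enoate and the vinyl iodide are too electron-poor to react.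

Step 9
Reactants: 16 threo epoxy alcohol
Product: 17 methyl (2E,5R)-5-{(2S,3S)-3-[(3Z)-4-iodopent-3-en-1-yl]-3-methyloxiran-2-yl}-3-methyl-5-(triethylsilyloxy)pent-2-enoate
Conditions: Et3SiCl, imidazole, DMAP (cat.), CH2Cl2, 0 °C → rt
Reagents that add atoms: chlorotriethylsilane, CC[Si](Cl)(CC)CC
Why: Silylation under mild base should mask the future C2 hydroxyl as a triethylsilyl ether that survives the following steps and can be removed by buffered fluoride.

Step 10
Reactants: 17 silyl-protected epoxy enoate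
Product: 18 (2E,5R)-5-{(2S,3S)-3-[(3Z)-4-iodopent-3-en-1-yl]-3-methyloxiran-2-yl}-3-methyl-5-(triethylsilyloxy)pent-2-en-1-ol
Conditions: DIBAL-H (2.5 equiv), CH2Cl2, −78 °C; aq. Rochelle salt
Reagents that add atoms: none
Why: 1,2-Reduction of the enoate by DIBAL-H at −78 °C should give the E-allylic alcohol while the trisubstituted epoxide, the silyl ether and the vinyl iodide remain intact.

Step 11
Reactants: 18 allylic alcohol
Product: 19 {(2S,3S)-3-[(2R)-2-{(2S,3S)-3-[(3Z)-4-iodopent-3-en-1-yl]-3-methyloxiran-2-yl}-2-(triethylsilyloxy)ethyl]-3-methyloxiran-2-yl}methanol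
Conditions: Ti(Oi-Pr)4 (10 mol%), L-(+)-DET (12 mol%), t-BuOOH, 4 Å MS, CH2Cl2, −20 °C
Reagents that add atoms: tert-butyl hydroperoxide, CC(C)(C)OO
Why: The Sharpless asymmetric epoxidation with L-(+)-diethyl tartrate is reagent-controlled and should give the (2S,3S)-epoxy alcohol from the E-trisubstituted allylic alcohol, as it does for geraniol; this sets C4 and C5.

Step 12
Reactants: 19 bis-epoxy alcohol with (Z)-vinyl iodide; 20 2-(iodomethyl)-4,4,5,5-tetramethyl-1,3,2-dioxaborolane
Product: 22 {(2S,3S)-3-[(2R)-2-{(2S,3S)-3-methyl-3-[(3Z)-4-methyl-5-(4,4,5,5-tetramethyl-1,3,2-dioxaborolan-2-yl)pent-3-en-1-yl]oxiran-2-yl}-2-(triethylsilyloxy)ethyl]-3-methyloxiran-2-yl}methanol, via borylmethylzinc iodide 21 (not isolated)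
Conditions: 20, Zn dust, THF, rt; then 19, Pd(PPh3)4 (5 mol%), THF, rt → 40 °C (3 equiv of the zinc reagent)
Reagents that add atoms: none
Why: Negishi-type cross-coupling of (pinacolatoboryl)methylzinc iodide with alkenyl iodides proceeds with retention of olefin geometry and should give the (Z)-allylboronate; the organozinc does not attack epoxides, and the excess covers protonolysis by the free hydroxyl.

Step 13
Reactants: 22 (Z)-allylboronate bis-epoxy alcohol
Product: 25 (1S,2R,4S,5S,6R,7S,10S)-1,10:4,5-diepoxy-2-(triethylsilyloxy)germacr-11-en-6-ol (ten-membered ring, C6–OH and C7-isopropenyl cis), via epoxy aldehyde 23 (not isolated), via macrocyclic borate 24 (not isolated)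
Conditions: Dess–Martin periodinane, NaHCO3, CH2Cl2, 0 °C; aq. Na2S2O3/NaHCO3 wash; then toluene (2 mM), 70 °C; pH 7 buffer work-up
Reagents that add atoms: none
Why: Dess–Martin oxidation gives the (2R,3S)-epoxy aldehyde 23, whose carbonyl oxygen binds boron while the γ-carbon (C7) of the (Z)-allylboronate attacks the carbonyl carbon through a six-membered chair (Zimmerman–Traxler-type) transition state with allylic transposition, giving borate 24, which is hydrolysed on work-up. The closest known reactions are intramolecular allylborations of ω-formyl allylboronates to five- to eight-membered rings and the closure of 12-halo-2,3-epoxyfarnesal-type chains to 4,5-epoxygermacran-6-ols by intramolecular carbonyl allylation. The ten-membered ring closes in the 10-exo-trig mode with respect to the carbonyl group, at 2 mM so that intermolecular allylboration is suppressed. C7 is controlled by the olefin geometry: in the chair the chain carbon C8, cis to the CH2B group, is axial and the aldehyde substituent equatorial, which should give the syn homoallylic alcohol, that is C6–O and C7–C11 cis on the ring. C6 is controlled by the C4–C5 epoxide: the aldehyde reacts in its s-trans conformation with its hydrogen turned towards the cis methyl group on C4, C7 attacks anti to the C5–O bond, and the ring chain can only pass on the face opposite the oxirane oxygen, which together should give 6R. The step needs the boronate to keep its Z geometry (pinacol allylboronates do not undergo 1,3-boron shift at this temperature) and both epoxides to survive, which the neutral, Lewis-acid-free conditions secure.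

Step 14
Reactants: 25 macrocyclic alcohol
Product: 26 (1S,2R,4S,5S,6R,7S,10S)-1,10:4,5-diepoxy-2-(triethylsilyloxy)germacr-11-en-6-yl acetate
Conditions: Ac2O, pyridine, DMAP (cat.), CH2Cl2, rt
Reagents that add atoms: acetic anhydride, CC(=O)OC(C)=O
Why: DMAP-catalysed acylation should acetylate the hindered secondary C6 alcohol without affecting the epoxides or the silyl ether.

Step 15
Reactants: 26 isopropenyl acetate
Product: 27 (1S,2R,4S,5S,6R,7S,10S)-1,10:4,5-diepoxy-2-(triethylsilyloxy)germacran-6-yl acetate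
Conditions: H2 (1–3 atm), RhCl(PPh3)3 (10 mol%), benzene–EtOH, rt
Reagents that add atoms: none
Why: Homogeneous hydrogenation with Wilkinson's catalyst should saturate the 1,1-disubstituted olefin, the only C=C bond present, to the isopropyl group without hydrogenolysis of the non-allylic epoxides and without creating a stereocentre.

Step 16
Reactants: 27 silyl ether
Product: 28 (1S,2R,4S,5S,6R,7S,10S)-1,10:4,5-diepoxy-2-hydroxygermacran-6-yl acetate
Conditions: TBAF, AcOH (1:1), THF, 0 °C → rt
Reagents that add atoms: none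
Why: Fluoride cleaves the triethylsilyl ether, and buffering with acetic acid should prevent Payne rearrangement of the liberated epoxy alkoxide and loss of the acetate.

Step 17
Reactants: 28 C2 alcohol; 29 angelic acid, (2Z)-2-methylbut-2-enoic acid
Product: 31 target, (1S,2R,4S,5S,6R,7S,10S)-6-acetoxy-1,10:4,5-diepoxygermacran-2-yl (2Z)-2-methylbut-2-enoate, via mixed anhydride 30 (not isolated)
Conditions: 29, 2,4,6-Cl3C6H2COCl, Et3N, toluene, rt, filter; then 28, toluene, 80 °C
Reagents that add atoms: none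
Why: Yamaguchi-type esterification through the angelic 2,4,6-trichlorobenzoic mixed anhydride, run without DMAP, is the protocol used for hindered angelates because it should avoid Z→E isomerisation to the tiglate; the ammonium chloride is filtered off before heating to protect the epoxides.

Compound list
1 | geranyl acetate, (2E)-3,7-dimethylocta-2,6-dien-1-yl acetate | CC(=O)OC/C=C(\C)CCC=C(C)C | starting material
2 | (2E)-5-(3,3-dimethyloxiran-2-yl)-3-methylpent-2-en-1-yl acetate (racemic) | CC(=O)OC/C=C(\C)CCC1OC1(C)C | intermediate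
3 | (2E)-6,7-dihydroxy-3,7-dimethyloct-2-en-1-yl acetate (racemic) | CC(=O)OC/C=C(\C)CCC(O)C(C)(C)O | intermediate
4 | (2E)-3-methyl-6-oxohex-2-en-1-yl acetate | CC(=O)OC/C=C(\C)CCC=O | intermediate
5 | ethyltriphenylphosphonium iodide | CC[P+](c1ccccc1)(c1ccccc1)c1ccccc1.[I-] | starting material
6 | ethylidenetriphenylphosphorane | CC=P(c1ccccc1)(c1ccccc1)c1ccccc1 | intermediate
7 | (1-iodoethyl)triphenylphosphonium iodide | CC(I)[P+](c1ccccc1)(c1ccccc1)c1ccccc1.[I-] | intermediate
8 | (1-iodoethylidene)triphenylphosphorane | CC(I)=P(c1ccccc1)(c1ccccc1)c1ccccc1 | intermediate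
9 | (2E,6Z)-7-iodo-3-methylocta-2,6-dien-1-yl acetate | CC(=O)OC/C=C(\C)CC/C=C(\I)C | intermediate
10 | (2E,6Z)-7-iodo-3-methylocta-2,6-dien-1-ol | OC/C=C(\C)CC/C=C(\I)C | intermediate
11 | (2E,6Z)-7-iodo-3-methylocta-2,6-dienal | O=C/C=C(\C)CC/C=C(\I)C | intermediate
12 | methyl 3-methylbut-2-enoate | COC(=O)C=C(C)C | starting material
13 | tert-butyl[(1-methoxy-3-methylbuta-1,3-dien-1-yl)oxy]dimethylsilane | C=C(C)C=C(OC)O[Si](C)(C)C(C)(C)C | intermediate
14 | methyl (2E,5R,6E,10Z)-11-iodo-3,7-dimethyl-5-(trichlorosilyloxy)dodeca-2,6,10-trienoate | COC(=O)/C=C(\C)C[C@@H](O[Si](Cl)(Cl)Cl)/C=C(\C)CC/C=C(\I)C | intermediate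
15 | methyl (2E,5R,6E,10Z)-5-hydroxy-11-iodo-3,7-dimethyldodeca-2,6,10-trienoate | COC(=O)/C=C(\C)C[C@@H](O)/C=C(\C)CC/C=C(\I)C | intermediate
16 | methyl (2E,5R)-5-hydroxy-5-{(2S,3S)-3-[(3Z)-4-iodopent-3-en-1-yl]-3-methyloxiran-2-yl}-3-methylpent-2-enoate | COC(=O)/C=C(\C)C[C@@H](O)[C@@H]1O[C@@]1(C)CC/C=C(\I)C | intermediate
17 | methyl (2E,5R)-5-{(2S,3S)-3-[(3Z)-4-iodopent-3-en-1-yl]-3-methyloxiran-2-yl}-3-methyl-5-(triethylsilyloxy)pent-2-enoate | COC(=O)/C=C(\C)C[C@@H](O[Si](CC)(CC)CC)[C@@H]1O[C@@]1(C)CC/C=C(\I)C | intermediate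
18 | (2E,5R)-5-{(2S,3S)-3-[(3Z)-4-iodopent-3-en-1-yl]-3-methyloxiran-2-yl}-3-methyl-5-(triethylsilyloxy)pent-2-en-1-ol | OC/C=C(\C)C[C@@H](O[Si](CC)(CC)CC)[C@@H]1O[C@@]1(C)CC/C=C(\I)C | intermediate
19 | {(2S,3S)-3-[(2R)-2-{(2S,3S)-3-[(3Z)-4-iodopent-3-en-1-yl]-3-methyloxiran-2-yl}-2-(triethylsilyloxy)ethyl]-3-methyloxiran-2-yl}methanol | OC[C@@H]1O[C@@]1(C)C[C@@H](O[Si](CC)(CC)CC)[C@@H]1O[C@@]1(C)CC/C=C(\I)C | intermediate
20 | 2-(iodomethyl)-4,4,5,5-tetramethyl-1,3,2-dioxaborolane | ICB1OC(C)(C)C(C)(C)O1 | starting material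
21 | [(4,4,5,5-tetramethyl-1,3,2-dioxaborolan-2-yl)methyl]zinc iodide | I[Zn]CB1OC(C)(C)C(C)(C)O1 | intermediate
22 | {(2S,3S)-3-[(2R)-2-{(2S,3S)-3-methyl-3-[(3Z)-4-methyl-5-(4,4,5,5-tetramethyl-1,3,2-dioxaborolan-2-yl)pent-3-en-1-yl]oxiran-2-yl}-2-(triethylsilyloxy)ethyl]-3-methyloxiran-2-yl}methanol | OC[C@@H]1O[C@@]1(C)C[C@@H](O[Si](CC)(CC)CC)[C@@H]1O[C@@]1(C)CC/C=C(\CB1OC(C)(C)C(C)(C)O1)C | intermediate
23 | (2R,3S)-3-[(2R)-2-{(2S,3S)-3-methyl-3-[(3Z)-4-methyl-5-(4,4,5,5-tetramethyl-1,3,2-dioxaborolan-2-yl)pent-3-en-1-yl]oxiran-2-yl}-2-(triethylsilyloxy)ethyl]-3-methyloxirane-2-carbaldehyde | O=C[C@@H]1O[C@@]1(C)C[C@@H](O[Si](CC)(CC)CC)[C@@H]1O[C@@]1(C)CC/C=C(\CB1OC(C)(C)C(C)(C)O1)C | intermediate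
24 | pinacol borate of 25 (O-boryl ether at C6) | CC[Si](CC)(CC)O[C@@H]1C[C@]2(C)O[C@H]2[C@H](OB3OC(C)(C)C(C)(C)O3)[C@H](C(C)=C)CC[C@]2(C)O[C@@H]12 | intermediate
25 | (1S,2R,4S,5S,6R,7S,10S)-1,10:4,5-diepoxy-2-(triethylsilyloxy)germacr-11-en-6-ol | CC[Si](CC)(CC)O[C@@H]1C[C@]2(C)O[C@H]2[C@H](O)[C@H](C(C)=C)CC[C@]2(C)O[C@@H]12 | intermediate
26 | (1S,2R,4S,5S,6R,7S,10S)-1,10:4,5-diepoxy-2-(triethylsilyloxy)germacr-11-en-6-yl acetate | CC[Si](CC)(CC)O[C@@H]1C[C@]2(C)O[C@H]2[C@H](OC(C)=O)[C@H](C(C)=C)CC[C@]2(C)O[C@@H]12 | intermediate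
27 | (1S,2R,4S,5S,6R,7S,10S)-1,10:4,5-diepoxy-2-(triethylsilyloxy)germacran-6-yl acetate | CC[Si](CC)(CC)O[C@@H]1C[C@]2(C)O[C@H]2[C@H](OC(C)=O)[C@H](C(C)C)CC[C@]2(C)O[C@@H]12 | intermediate
28 | (1S,2R,4S,5S,6R,7S,10S)-1,10:4,5-diepoxy-2-hydroxygermacran-6-yl acetate | O[C@@H]1C[C@]2(C)O[C@H]2[C@H](OC(C)=O)[C@H](C(C)C)CC[C@]2(C)O[C@@H]12 | intermediate
29 | angelic acid, (2Z)-2-methylbut-2-enoic acid | C/C=C(/C)C(=O)O | starting material
30 | (2Z)-2-methylbut-2-enoic 2,4,6-trichlorobenzoic anhydride | C/C=C(/C)C(=O)OC(=O)c1c(Cl)cc(Cl)cc1Cl | intermediate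
31 | (1S,2R,4S,5S,6R,7S,10S)-6-acetoxy-1,10:4,5-diepoxygermacran-2-yl (2Z)-2-methylbut-2-enoate | C/C=C(/C)C(=O)O[C@@H]1C[C@]2(C)O[C@H]2[C@H](OC(C)=O)[C@H](C(C)C)CC[C@]2(C)O[C@@H]12 | target

Total step count: 17. Longest linear sequence: 16 steps (steps 1–5 and 7–17); step 6 is a one-step branch.

Steps most likely to fail

Step 13. The ring closure may be too slow at high dilution, so that intermolecular allylboration (oligomerisation) or thermal decay of the epoxy aldehyde competes, and a competing chair on the other aldehyde face would erode the C6/C7 selectivity. The fallback replaces allylboration by umpolung of a π-allylpalladium and sets out from 19. Dess–Martin oxidation would give the epoxy aldehyde F1, still carrying the vinyl iodide. Stille coupling with (tributylstannyl)methanol (Pd(PPh3)4, dioxane, 80 °C) would give the (Z)-allylic alcohol F2 with retention of geometry, and MsCl, LiCl, s-collidine in DMF at 0 °C would give the allylic chloride F3. Cyclisation with PdCl2(PPh3)2 (cat.), Et2Zn and K2CO3 in DMA at high dilution, conditions known to close 12-chloro-2,3-epoxyfarnesal-type chains to ten-membered 4,5-epoxygermacran-6-ols, should return to the route at 25. Because the allylzinc intermediate equilibrates, the C7 configuration would then rest on the macrocyclic transition state and not on the olefin geometry, and would have to be verified.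

Step 12. Zinc iodide may open the 2,3-epoxy alcohol, and the free hydroxyl may protonate the zinc reagent before coupling. The fallback installs boron first and the methylene second, from 19. Miyaura borylation (B2pin2, PdCl2(PPh3)2, PPh3, KOPh, toluene, 50 °C) would give the alkenyl pinacolboronate F4 with boron in place of iodine and the same olefin geometry. Matteson homologation with LiCH2Cl (BrCH2Cl, n-BuLi, THF, −78 °C → rt, one extra equivalent of base for the hydroxyl) inserts CH2 into the C–B bond with retention and should return to the route at 22.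

Step 8. Facial selectivity in the substrate-controlled epoxidation may be insufficient, giving the erythro isomer alongside the threo one. The fallback uses reagent control followed by inversion and sets out from 11 and 13. The aldol reaction of step 7 run with the (S,S)-catalyst would give the (5S)-alcohol F5. Sharpless epoxidation with L-(+)-diisopropyl tartrate, for which the (S)-carbinol is the fast-reacting, erythro-selective enantiomer, would give the (5S,6S,7S)-epoxy alcohol F6. Mitsunobu inversion (4-nitrobenzoic acid, PPh3, DIAD, THF) would give the (5R)-4-nitrobenzoate F7, and K2CO3 in MeOH at 0 °C should return to the route at 16.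

Further compounds
F1 | step 13 | (2R,3S)-3-[(2R)-2-{(2S,3S)-3-[(3Z)-4-iodopent-3-en-1-yl]-3-methyloxiran-2-yl}-2-(triethylsilyloxy)ethyl]-3-methyloxirane-2-carbaldehyde | O=C[C@@H]1O[C@@]1(C)C[C@@H](O[Si](CC)(CC)CC)[C@@H]1O[C@@]1(C)CC/C=C(\I)C
F2 | step 13 | (2R,3S)-3-[(2R)-2-{(2S,3S)-3-[(3Z)-5-hydroxy-4-methylpent-3-en-1-yl]-3-methyloxiran-2-yl}-2-(triethylsilyloxy)ethyl]-3-methyloxirane-2-carbaldehyde | O=C[C@@H]1O[C@@]1(C)C[C@@H](O[Si](CC)(CC)CC)[C@@H]1O[C@@]1(C)CC/C=C(\CO)C
F3 | step 13 | (2R,3S)-3-[(2R)-2-{(2S,3S)-3-[(3Z)-5-chloro-4-methylpent-3-en-1-yl]-3-methyloxiran-2-yl}-2-(triethylsilyloxy)ethyl]-3-methyloxirane-2-carbaldehyde | O=C[C@@H]1O[C@@]1(C)C[C@@H](O[Si](CC)(CC)CC)[C@@H]1O[C@@]1(C)CC/C=C(\CCl)C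
F4 | step 12 | {(2S,3S)-3-[(2R)-2-{(2S,3S)-3-methyl-3-[(3E)-4-(4,4,5,5-tetramethyl-1,3,2-dioxaborolan-2-yl)pent-3-en-1-yl]oxiran-2-yl}-2-(triethylsilyloxy)ethyl]-3-methyloxiran-2-yl}methanol | OC[C@@H]1O[C@@]1(C)C[C@@H](O[Si](CC)(CC)CC)[C@@H]1O[C@@]1(C)CC/C=C(\B1OC(C)(C)C(C)(C)O1)C
F5 | step 8 | methyl (2E,5S,6E,10Z)-5-hydroxy-11-iodo-3,7-dimethyldodeca-2,6,10-trienoate | COC(=O)/C=C(\C)C[C@H](O)/C=C(\C)CC/C=C(\I)C
F6 | step 8 | methyl (2E,5S)-5-hydroxy-5-{(2S,3S)-3-[(3Z)-4-iodopent-3-en-1-yl]-3-methyloxiran-2-yl}-3-methylpent-2-enoate | COC(=O)/C=C(\C)C[C@H](O)[C@@H]1O[C@@]1(C)CC/C=C(\I)C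
F7 | step 8 | methyl (2E,5R)-5-{(2S,3S)-3-[(3Z)-4-iodopent-3-en-1-yl]-3-methyloxiran-2-yl}-3-methyl-5-(4-nitrobenzoyloxy)pent-2-enoate | COC(=O)/C=C(\C)C[C@@H](OC(=O)c1ccc(cc1)[N+](=O)[O-])[C@@H]1O[C@@]1(C)CC/C=C(\I)C
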